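**Retrosynthetic overview**

1. The target is a fully substituted 2,5-dihydroxy-1,4-benzoquinone with a single six-membered carbocycle: henicosyl on C1, methyl on C4 (para to it), oxygen on C2, C3, C5 and C6. The strategy rests on this ring being reachable from a 5-alkyl-2-methylresorcinol in which C3 and C5 already carry oxygen and C2 and C6 are still C–H.
2. Endgame: target 22 ⇐ tetraacetate 20 (hydrolysis, air) ⇐ hydroxyquinone 18 (acetoxylation of the last ring C–H) ⇐ resorcinol 17 (oxidation para to a hydroxyl) ⇐ monosilyl ether 16.
3. Key disconnection: the benzene ring of 16 is cut at C4–C5 and C2–C3 into 1-(triisopropylsilyloxy)propyne 11 (C3 with its oxygen, C4 with its methyl) and 3-henicosylcyclobutenone 7 (C5 as carbonyl, C6, C1 with the chain, C2).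
4. 7 ⇐ tricos-1-yne 3 + dichloroketene (from 4); 3 ⇐ docosanal 2 ⇐ docosan-1-ol 1; 11 ⇐ ethyl acetate 8 through a lithium ynolate.
5. Ring order: the four-membered ring of 7 is made first and sacrificed; the only ring of the target is closed in step 6 and then raised to the quinone oxidation level.

Key step: step 6

Remark: the target is achiral and its dihydroxyquinone core has two degenerate tautomers, so only the substitution pattern has to be matched.

**Route**

Step 1
Reactants: 1 docosan-1-ol
Product: 2 docosanal
Conditions: TEMPO (cat.), PhI(OAc)2, CH2Cl2, rt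
Reagents that add atoms: none
Why: Nitroxyl-catalysed (oxoammonium) oxidation of a primary alcohol stops at the aldehyde when water is absent, and the saturated chain offers no other reactive site.

Step 2
Reactants: 2 docosanal
Product: 3 tricos-1-yne
Conditions: MeC(O)C(N2)P(O)(OMe)2, K2CO3, MeOH/THF, 0 °C to rt
Reagents that add atoms: dimethyl (1-diazo-2-oxopropyl)phosphonate, CC(=O)C(=[N+]=[N-])P(=O)(OC)OC
Why: Ohira–Bestmann form of the Seyferth–Gilbert homologation: methanolysis frees the diazomethylphosphonate anion, which olefinates the aldehyde, and loss of N2 with a 1,2-hydride shift of the alkylidene carbene gives the terminal alkyne one carbon longer.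

Step 3
Reactants: 3 tricos-1-yne; 4 trichloroacetyl chloride
Product: 6 4,4-dichloro-3-henicosylcyclobut-2-en-1-one, via dichloroketene 5 (not isolated)
Conditions: Zn(Cu), Et2O/DME, rt, slow addition of 4
Reagents that add atoms: none
Why: Zinc dechlorinates 4 to dichloroketene, which adds to terminal alkynes in a known [2+2] cycloaddition; the terminal alkyne carbon bonds to the ketene carbonyl carbon, so the chain ends up on C3 next to the CCl2 group.

Step 4
Reactants: 6 4,4-dichloro-3-henicosylcyclobut-2-en-1-one
Product: 7 3-henicosylcyclobut-2-en-1-one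
Conditions: Zn dust, AcOH, TMEDA, EtOH/THF, 0 °C to rt
Reagents that add atoms: none
Why: Zinc reductively removes both α-chlorines through zinc enolates that acetic acid protonates, and the amine-buffered medium is the standard one that keeps the strained enone from isomerising or opening.

Step 5
Reactants: 8 ethyl acetate
Product: 11 triisopropyl(prop-1-yn-1-yloxy)silane, via lithium 1,1-dibromoprop-1-en-2-olate 9 (not isolated), via lithium prop-1-yn-1-olate 10 (not isolated)
Conditions: CH2Br2, LiTMP (2.2 equiv), THF, −78 °C; n-BuLi, −78 °C to rt; TIPSOTf, −78 to 0 °C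
Reagents that add atoms: dibromomethane, BrCBr; triisopropylsilyl trifluoromethanesulfonate, CC(C)[Si](C(C)C)(C(C)C)OS(=O)(=O)C(F)(F)F
Why: Kowalski ester homologation stopped at the ynolate: dibromomethyllithium adds to the ester, the adduct collapses and is deprotonated to enolate 9, bromine–lithium exchange gives a carbenoid whose 1,2-methyl shift furnishes ynolate 10, and the bulky silyl triflate silylates it on oxygen.

Step 6
Reactants: 7 3-henicosylcyclobut-2-en-1-one; 11 triisopropyl(prop-1-yn-1-yloxy)silane
Product: 16 5-henicosyl-2-methyl-3-(triisopropylsilyloxy)phenol, via vinylketene 12 (not isolated), via vinylcyclobutenone 13 (not isolated), via dienylketene 14 (not isolated), via cyclohexadienone 15 (not isolated)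
Conditions: 11 (1.3 equiv), toluene (0.2 M), 80 °C then 110 °C, N2
Reagents that add atoms: none
Why: Danheiser benzannulation: near 80 °C cyclobutenone 7 opens reversibly by 4π electrocyclic cleavage to vinylketene 12, which the electron-rich siloxyalkyne 11 traps in a regioselective [2+2] cycloaddition to give 4-vinylcyclobutenone 13. A second 4π opening of 13 gives dienylketene 14, whose 6π electrocyclisation closes the six-membered carbocycle between the ketene carbon C5 and the terminal methylene C6 as cyclohexadienone 15, and enolisation delivers phenol 16. The closest known reaction type is the thermal annulation of 3-alkylcyclobutenones with alkoxy- and siloxyalkynes to 5-alkylresorcinol monoethers, of which this is a direct case. No stereocenter is created. The selectivity needed is the orientation of the [2+2] step: the siloxy oxygen polarises the alkyne so that its methyl-bearing carbon is the nucleophilic end and bonds to the ketene carbonyl carbon (C4–C5), leaving the oxygen-bearing carbon to bond to the ketene CH (C2–C3), which places the methyl between the two oxygens and para to the chain. A modest excess of 11 at moderate dilution is meant to keep the phenol product from competing for the ketene.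

Step 7
Reactants: 16 5-henicosyl-2-methyl-3-(triisopropylsilyloxy)phenol
Product: 17 5-henicosyl-2-methylbenzene-1,3-diol
Conditions: TBAF, AcOH, THF, 0 °C to rt
Reagents that add atoms: none
Why: Fluoride cleaves the aryl silyl ether by Si–F bond formation, and the acetic acid buffer keeps the electron-rich resorcinol from sitting as a phenoxide in air.

Step 8
Reactants: 17 5-henicosyl-2-methylbenzene-1,3-diol
Product: 18 5-henicosyl-3-hydroxy-2-methylcyclohexa-2,5-diene-1,4-dione
Conditions: (KSO3)2NO, aq KH2PO4, acetone/THF, rt
Reagents that add atoms: potassium nitrosodisulfonate, [K+].[K+].[O]N(S(=O)(=O)[O-])S(=O)(=O)[O-]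
Why: Teuber oxidation: one nitroxyl radical abstracts the phenolic hydrogen, a second couples at the free carbon para to that hydroxyl (the two ring C–H positions are equivalent by symmetry), and loss of imidodisulfonate gives the para-quinone with the other hydroxyl retained.

Step 9
Reactants: 18 5-henicosyl-3-hydroxy-2-methylcyclohexa-2,5-diene-1,4-dione
Product: 20 3-henicosyl-6-methylbenzene-1,2,4,5-tetrayl tetraacetate, via acetoxyquinone 19 (not isolated)
Conditions: Ac2O, conc. H2SO4 (cat.), rt to 40 °C
Reagents that add atoms: acetic anhydride, CC(=O)OC(C)=O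
Why: Thiele–Winter acetoxylation: acid-catalysed O-acetylation gives 19, acetate then adds in conjugate fashion to the only unsubstituted quinone carbon (para to the acetoxy group, the position such donors direct to), and enolisation with exhaustive acetylation gives the fully substituted tetraacetoxyarene.

Step 10
Reactants: 20 3-henicosyl-6-methylbenzene-1,2,4,5-tetrayl tetraacetate
Product: 22 3-henicosyl-2,5-dihydroxy-6-methylcyclohexa-2,5-diene-1,4-dione, via tetrol 21 (not isolated)
Conditions: NaOH, MeOH/THF/H2O, air, rt; then aq HCl
Reagents that add atoms: none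
Why: Saponification of the four aryl acetates frees the air-sensitive tetrol 21, whose anion is oxidised by O2 to the 2,5-dihydroxy-1,4-benzoquinone (either para pair of oxygens gives the same compound), and acidification liberates the target 22.

**Compound list**

1 | docosan-1-ol | CCCCCCCCCCCCCCCCCCCCCCO | starting material
2 | docosanal | CCCCCCCCCCCCCCCCCCCCCC=O | intermediate
3 | tricos-1-yne | CCCCCCCCCCCCCCCCCCCCCC#C | intermediate
4 | trichloroacetyl chloride | ClC(=O)C(Cl)(Cl)Cl | starting material
5 | dichloroketene (2,2-dichloroethen-1-one) | O=C=C(Cl)Cl | intermediate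
6 | 4,4-dichloro-3-henicosylcyclobut-2-en-1-one | CCCCCCCCCCCCCCCCCCCCCC1=CC(=O)C1(Cl)Cl | intermediate
7 | 3-henicosylcyclobut-2-en-1-one | CCCCCCCCCCCCCCCCCCCCCC1=CC(=O)C1 | intermediate
8 | ethyl acetate | CCOC(C)=O | starting material
9 | lithium 1,1-dibromoprop-1-en-2-olate | [Li+].CC([O-])=C(Br)Br | intermediate
10 | lithium prop-1-yn-1-olate | [Li+].CC#C[O-] | intermediate
11 | triisopropyl(prop-1-yn-1-yloxy)silane | CC#CO[Si](C(C)C)(C(C)C)C(C)C | intermediate
12 | 3-methylidenetetracos-1-en-1-one (vinylketene) | CCCCCCCCCCCCCCCCCCCCCC(=C)C=C=O | intermediate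
13 | rac-2-methyl-4-(tricos-1-en-2-yl)-3-(triisopropylsilyloxy)cyclobut-2-en-1-one | CCCCCCCCCCCCCCCCCCCCCC(=C)C1C(=O)C(C)=C1O[Si](C(C)C)(C(C)C)C(C)C | intermediate
14 | (3E)-2-methyl-5-methylidene-3-(triisopropylsilyloxy)hexacosa-1,3-dien-1-one (dienylketene) | CCCCCCCCCCCCCCCCCCCCCC(=C)/C=C(/O[Si](C(C)C)(C(C)C)C(C)C)C(C)=C=O | intermediate
15 | 5-henicosyl-2-methyl-3-(triisopropylsilyloxy)cyclohexa-2,4-dien-1-one | CCCCCCCCCCCCCCCCCCCCCC1=CC(O[Si](C(C)C)(C(C)C)C(C)C)=C(C)C(=O)C1 | intermediate
16 | 5-henicosyl-2-methyl-3-(triisopropylsilyloxy)phenol | CCCCCCCCCCCCCCCCCCCCCc1cc(O)c(C)c(O[Si](C(C)C)(C(C)C)C(C)C)c1 | intermediate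
17 | 5-henicosyl-2-methylbenzene-1,3-diol | CCCCCCCCCCCCCCCCCCCCCc1cc(O)c(C)c(O)c1 | intermediate
18 | 5-henicosyl-3-hydroxy-2-methylcyclohexa-2,5-diene-1,4-dione | CCCCCCCCCCCCCCCCCCCCCC1=CC(=O)C(C)=C(O)C1=O | intermediate
19 | 5-henicosyl-2-methyl-3,6-dioxocyclohexa-1,4-dien-1-yl acetate | CCCCCCCCCCCCCCCCCCCCCC1=CC(=O)C(C)=C(OC(C)=O)C1=O | intermediate
20 | 3-henicosyl-6-methylbenzene-1,2,4,5-tetrayl tetraacetate | CCCCCCCCCCCCCCCCCCCCCc1c(OC(C)=O)c(OC(C)=O)c(C)c(OC(C)=O)c1OC(C)=O | intermediate
21 | 3-henicosyl-6-methylbenzene-1,2,4,5-tetrol | CCCCCCCCCCCCCCCCCCCCCc1c(O)c(O)c(C)c(O)c1O | intermediate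
22 | 3-henicosyl-2,5-dihydroxy-6-methylcyclohexa-2,5-diene-1,4-dione | CCCCCCCCCCCCCCCCCCCCCC1=C(O)C(=O)C(C)=C(O)C1=O | target

**Step count and risks**

Total step count: 10. Longest linear sequence: 9 steps (steps 1–4 and 6–10); step 5 is a one-step side branch.

Steps most likely to fail:

Step 6 (benzannulation). The vinylketene may be consumed by dimerisation or by O-acylation of the phenol as it forms, or the siloxyalkyne may be lost thermally before it is trapped, so the ring is closed in low conversion. The fallback builds the arene without any ketene chemistry; it sets out from docosanal 2 and comes back at resorcinol 17. Wittig reaction of 2 with 1-(triphenylphosphoranylidene)butan-2-one (toluene, 80 °C) should give (E)-hexacos-4-en-3-one F1. Michael addition of dimethyl malonate followed by Claisen ring closure (NaOMe, MeOH, reflux) would give methyl 6-henicosyl-3-methyl-2,4-dioxocyclohexane-1-carboxylate F2. Saponification and decarboxylation (aq NaOH, then HCl, heat) would give 5-henicosyl-2-methylcyclohexane-1,3-dione F3. Dehydrogenative aromatisation (Pd/C, mesitylene, reflux) would then give 17, which continues with step 8.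

Step 9 (Thiele–Winter acetoxylation). Conjugate addition of acetate to a trisubstituted, donor-bearing quinone may be too slow, so that only O-acetylation occurs or the quinone degrades in strong acid. The fallback replaces acid-catalysed addition by halogenation and hydrolysis; it sets out from hydroxyquinone 18 and comes back at target 22. Bromination of the remaining quinone C–H by addition–elimination (Br2, AcOH, rt) should give 2-bromo-3-henicosyl-5-hydroxy-6-methylcyclohexa-2,5-diene-1,4-dione F4. Displacement of the vinylogous acyl bromide by hydroxide (aq NaOH, dioxane, rt; then aq HCl) would give 22, as in the classical hydrolysis of haloquinones to hydroxyquinones.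

Step 5 (siloxyalkyne). Enolisation of ethyl acetate may compete with carbenoid addition, lithium ethoxide may compete for the silyl triflate, and the small product may be lost on isolation. The fallback avoids ynolate chemistry by changing the ketenophile and the oxygen protecting group; it sets out from cyclobutenone 7 and comes back at resorcinol 17. Heating 7 with commercial 1-ethoxyprop-1-yne (toluene, 80 °C; excess alkyne removed; then 130 °C) should give, by the same cascade, 3-ethoxy-5-henicosyl-2-methylphenol F5. Cleavage of the ethyl ether with BBr3 (CH2Cl2, −78 °C to rt) would give 17.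

**Further compounds**

F1 | step 6 | (E)-hexacos-4-en-3-one | CCC(=O)/C=C/CCCCCCCCCCCCCCCCCCCCC
F2 | step 6 | methyl 6-henicosyl-3-methyl-2,4-dioxocyclohexane-1-carboxylate (mixture of stereoisomers and enol forms) | CCCCCCCCCCCCCCCCCCCCCC1CC(=O)C(C)C(=O)C1C(=O)OC
F3 | step 6 | 5-henicosyl-2-methylcyclohexane-1,3-dione | CCCCCCCCCCCCCCCCCCCCCC1CC(=O)C(C)C(=O)C1
F4 | step 9 | 2-bromo-3-henicosyl-5-hydroxy-6-methylcyclohexa-2,5-diene-1,4-dione | CCCCCCCCCCCCCCCCCCCCCC1=C(Br)C(=O)C(C)=C(O)C1=O
F5 | step 5 | 3-ethoxy-5-henicosyl-2-methylphenol | CCCCCCCCCCCCCCCCCCCCCc1cc(O)c(C)c(OCC)c1
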